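**Retrosynthetic overview**

1. Feature: the chain on ring A is C6–C1''H2–C2''H2–C3''(CH3)2OH. Its carbinol carbon C3'' lies three atoms from C6, and C6 is the free ortho neighbour of O5. An acyl carbon placed on O5 can therefore become C3'', with O5, C3'', C2'', C1'', C6 and C5 forming a temporary six-membered lactone (ring D).
2. Last disconnection: both C3''–CH3 bonds, by MeMgBr on the saturated lactone; this opens ring D and returns the 5-OH.
3. Key disconnection: C6–C1'', by palladium-catalysed intramolecular hydroarylation of the 5-O-propiolate 7 to the pyranone 8 (ring D closed). Hydrogenation then saturates C1''=C2'' and removes the benzyl groups.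
4. Precursor 7 comes from kaempferol by 7,4'-di-O-benzylation, 3-O-methylation and acylation of the 5-OH with propiolic acid.
5. Ring order: rings A, C and B arrive complete in kaempferol; ring D is the only ring made (step 4) and is opened again in step 6.

Key step: step 4

Remark: the target has no stereocentre, so no stereocontrol is needed.

Assumption: under carbonate conditions the hydroxyls of kaempferol are alkylated in the order 7-OH, 4'-OH, 3-OH, 5-OH, so two equivalents of benzyl bromide should end mainly on O7 and O4'; over-benzylated material is removed by chromatography.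

**Route**

Step 1
Reactants: 1 kaempferol; 2 benzyl bromide
Product: 3 7,4'-di-O-benzylkaempferol
Conditions: BnBr (2.1 equiv), K2CO3 (2.2 equiv), DMF, 0 °C to rt
Reagents that add atoms: benzyl bromide, BrCc1ccccc1
Why: Williamson ether synthesis in which the two most acidic hydroxyls (O7–H and O4'–H, both vinylogous to the C4 carbonyl and free of hydrogen bonds) should be benzylated before the hydrogen-bonded 3-OH and 5-OH.

Step 2
Reactants: 3 7,4'-di-O-benzylkaempferol; 4 iodomethane
Product: 5 7,4'-di-O-benzyl-3-O-methylkaempferol
Conditions: MeI (1.3 equiv), K2CO3 (1.5 equiv), DMF, rt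
Reagents that add atoms: iodomethane, CI
Why: Williamson O-methylation in which the enolic 3-OH reacts at room temperature, while the 5-OH, held in a six-membered hydrogen bond to the C4 carbonyl, should stay free under these mild conditions.

Step 3
Reactants: 5 7,4'-di-O-benzyl-3-O-methylkaempferol; 6 propiolic acid
Product: 7 7-(benzyloxy)-2-[4-(benzyloxy)phenyl]-3-methoxy-4-oxo-4H-chromen-5-yl prop-2-ynoate
Conditions: propiolic acid (2.5 equiv), DCC (2.5 equiv), DMAP (5 mol%), CH2Cl2, −20 °C to rt
Reagents that add atoms: propiolic acid, C#CC(=O)O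
Why: Steglich esterification of the only free hydroxyl (O5–H), in which the carbodiimide-activated acid is electrophilic enough for this hydrogen-bonded phenol and the small DMAP charge at low temperature holds back amine-triggered addition to the triple bond.

Step 4
Reactants: 7 7-(benzyloxy)-2-[4-(benzyloxy)phenyl]-3-methoxy-4-oxo-4H-chromen-5-yl prop-2-ynoate
Product: 8 5-(benzyloxy)-8-[4-(benzyloxy)phenyl]-9-methoxy-2H,10H-pyrano[2,3-f]chromene-2,10-dione
Conditions: Pd(OAc)2 (10 mol%), CF3CO2H/CH2Cl2 (1:4), 0 °C to rt
Reagents that add atoms: none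
Why: Pd(OAc)2 in CF3CO2H gives an electrophilic divalent palladium trifluoroacetate that binds the triple bond of 7; ring A carbon C6 then attacks the terminal alkyne carbon from the side opposite the metal, the arenium ion loses its proton, and the vinylpalladium carbon next to the carbonyl is protonated by the acid, which returns the catalyst without change of oxidation state. The closest known reaction type is the palladium-catalysed intramolecular hydroarylation of aryl alkynoates used to make coumarins, a Friedel–Crafts-type alkenylation. Ring D (O5, the carbonyl carbon, the two alkyne carbons, C6 and C5) closes in the 6-endo-dig mode, because the metal-bound ynoate is electrophilic at its beta carbon and the 5-exo alternative would put a strained exocyclic alkene on a five-membered lactone. No stereocentre is formed, and the ring fixes the new double bond as cis. The step needs site selectivity for C6 over C8, and the tether secures it: from O5 only C6 is within reach, the other neighbour of C5 being the fully substituted fusion carbon C4a, while the 7-benzyloxy group (ortho) and the ring C oxygen (para) keep C6 nucleophilic. Diluting the acid with CH2Cl2 should limit protonation of the ring C carbonyl and acidolysis of the aryl ester and the benzyl ethers.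

Step 5
Reactants: 8 5-(benzyloxy)-8-[4-(benzyloxy)phenyl]-9-methoxy-2H,10H-pyrano[2,3-f]chromene-2,10-dione
Product: 10 5-hydroxy-8-(4-hydroxyphenyl)-9-methoxy-3,4-dihydro-2H,10H-pyrano[2,3-f]chromene-2,10-dione, via debenzylated pyranone 9 (not isolated)
Conditions: H2 (4 atm), 10% Pd/C, THF/EtOAc, 40 °C
Reagents that add atoms: none
Why: Heterogeneous catalytic hydrogenation in which the two aryl benzyl ethers are cleaved by hydrogenolysis first and the coumarin-type lactone C=C is then saturated, while the tetrasubstituted C2=C3 bond of the 4-pyranone ring C should not be reduced and the alcohol-free solvent keeps the activated aryl lactone closed.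

Step 6
Reactants: 10 5-hydroxy-8-(4-hydroxyphenyl)-9-methoxy-3,4-dihydro-2H,10H-pyrano[2,3-f]chromene-2,10-dione; 11 methylmagnesium bromide
Product: 13 topazolin hydrate, via 6-(3-oxobutyl) ketone 12 (not isolated)
Conditions: MeMgBr (8 equiv), THF, 0 °C to rt; then sat. aq. NH4Cl
Reagents that add atoms: methylmagnesium bromide, C[Mg]Br
Why: Grignard double addition to an ester, in which two equivalents are spent on the 7- and 4'-hydroxyls, the first methyl addition to the aryl-ester lactone expels the O5 phenoxide and gives ketone 12, the second gives the tertiary alkoxide, the phenoxides conjugated or chelated to the C4 carbonyl shield ring C from the reagent, and the buffered quench avoids acid-promoted cyclization of the carbinol onto O5 or O7.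

**Compound list**

1 | kaempferol | O=c1c(O)c(-c2ccc(O)cc2)oc2cc(O)cc(O)c12 | starting material
2 | benzyl bromide | BrCc1ccccc1 | starting material
3 | 7,4'-di-O-benzylkaempferol (7-(benzyloxy)-2-[4-(benzyloxy)phenyl]-3,5-dihydroxy-4H-chromen-4-one) | O=c1c(O)c(-c2ccc(OCc3ccccc3)cc2)oc2cc(OCc3ccccc3)cc(O)c12 | intermediate
4 | iodomethane | CI | starting material
5 | 7,4'-di-O-benzyl-3-O-methylkaempferol (7-(benzyloxy)-2-[4-(benzyloxy)phenyl]-5-hydroxy-3-methoxy-4H-chromen-4-one) | COc1c(-c2ccc(OCc3ccccc3)cc2)oc2cc(OCc3ccccc3)cc(O)c2c1=O | intermediate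
6 | propiolic acid | C#CC(=O)O | starting material
7 | 7-(benzyloxy)-2-[4-(benzyloxy)phenyl]-3-methoxy-4-oxo-4H-chromen-5-yl prop-2-ynoate (key-step precursor) | C#CC(=O)Oc1cc(OCc2ccccc2)cc2oc(-c3ccc(OCc4ccccc4)cc3)c(OC)c(=O)c12 | intermediate
8 | 5-(benzyloxy)-8-[4-(benzyloxy)phenyl]-9-methoxy-2H,10H-pyrano[2,3-f]chromene-2,10-dione (key-step product; 2-pyranone ring D fused across O5 and C6 of the flavone) | COc1c(-c2ccc(OCc3ccccc3)cc2)oc2cc(OCc3ccccc3)c3ccc(=O)oc3c2c1=O | intermediate
9 | 5-hydroxy-8-(4-hydroxyphenyl)-9-methoxy-2H,10H-pyrano[2,3-f]chromene-2,10-dione (debenzylated pyranone, not isolated) | COc1c(-c2ccc(O)cc2)oc2cc(O)c3ccc(=O)oc3c2c1=O | intermediate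
10 | 5-hydroxy-8-(4-hydroxyphenyl)-9-methoxy-3,4-dihydro-2H,10H-pyrano[2,3-f]chromene-2,10-dione | COc1c(-c2ccc(O)cc2)oc2cc(O)c3CCC(=O)Oc3c2c1=O | intermediate
11 | methylmagnesium bromide | C[Mg]Br | starting material
12 | 5,7-dihydroxy-2-(4-hydroxyphenyl)-3-methoxy-6-(3-oxobutyl)-4H-chromen-4-one (present as its magnesium phenoxide, not isolated) | COc1c(-c2ccc(O)cc2)oc2cc(O)c(CCC(C)=O)c(O)c2c1=O | intermediate
13 | topazolin hydrate (5,7-dihydroxy-6-(3-hydroxy-3-methylbutyl)-2-(4-hydroxyphenyl)-3-methoxy-4H-chromen-4-one; no stereocentre) | COc1c(-c2ccc(O)cc2)oc2cc(O)c(CCC(C)(C)O)c(O)c2c1=O | target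

**Step count**

Total steps: 6. Longest linear sequence: 6 steps (kaempferol 1 to target 13).

**Steps most likely to fail**

Step 4. The cyclization may be too slow: protonation of the ring C carbonyl in the acid drains electron density from C6, so addition of trifluoroacetate to the alkyne and acidolysis of the activated aryl ester can overtake ring closure. The fallback gives up the tether and forms the C6–C1'' bond by cross-coupling. Setting out from 5, ring A is iodinated ortho to the free 5-OH with benzyltrimethylammonium dichloroiodate and CaCO3 in CH2Cl2/MeOH to give 7,4'-di-O-benzyl-6-iodo-3-O-methylkaempferol F1. A Heck reaction of this iodide with 2-methylbut-3-en-2-ol (Pd(OAc)2, Bu4NCl, NaHCO3, DMF, 90 °C) should give (E)-7,4'-di-O-benzyl-6-(3-hydroxy-3-methylbut-1-enyl)-3-O-methylkaempferol F2. Hydrogenation over 10% Pd/C then saturates the alkene and removes both benzyl groups, so the fallback rejoins the route at 13.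

Step 3. Acylation of the hydrogen-bonded 5-OH may lag, so that the activated propiolic acid is used up by amine-triggered oligomerization and by conjugate addition of the phenol to the triple bond. The fallback uses a silicon-capped acid chloride. Setting out from 5, the phenoxide is formed with NaH in THF and acylated with 3-(trimethylsilyl)propynoyl chloride (made from the commercial acid and oxalyl chloride) to give 7-(benzyloxy)-2-[4-(benzyloxy)phenyl]-3-methoxy-4-oxo-4H-chromen-5-yl 3-(trimethylsilyl)prop-2-ynoate F3. The silyl cap blocks conjugate addition during acylation and is then removed with catalytic AgNO3 in aqueous acetone, which rejoins the route at 7.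

Step 6. The magnesium phenoxides of 10 may precipitate, and enolization of ketone 12 may stop the addition halfway; prolonged warming with excess reagent then risks attack on ring C. The fallback replaces the phenoxide masking with silyl ethers so that the addition runs in solution at low temperature. Setting out from 10, both phenols are silylated (TBSCl, imidazole, DMF) to give 5-(tert-butyldimethylsilyloxy)-8-[4-(tert-butyldimethylsilyloxy)phenyl]-9-methoxy-3,4-dihydro-2H,10H-pyrano[2,3-f]chromene-2,10-dione F4. MeMgBr in THF at −78 to 0 °C (or MeLi with CeCl3) should open the aryl-ester lactone and add twice to give 7,4'-bis-O-(tert-butyldimethylsilyl) topazolin hydrate F5; the ring C carbonyl is far less electrophilic than the aryl ester and is chelated by the O5 magnesium phenoxide freed in the first addition. Bu4NF buffered with AcOH in THF removes the silyl groups and rejoins the route at 13.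

**Further compounds**

F1 | step 4 | 7,4'-di-O-benzyl-6-iodo-3-O-methylkaempferol | COc1c(-c2ccc(OCc3ccccc3)cc2)oc2cc(OCc3ccccc3)c(I)c(O)c2c1=O
F2 | step 4 | (E)-7,4'-di-O-benzyl-6-(3-hydroxy-3-methylbut-1-enyl)-3-O-methylkaempferol | COc1c(-c2ccc(OCc3ccccc3)cc2)oc2cc(OCc3ccccc3)c(/C=C/C(C)(C)O)c(O)c2c1=O
F3 | step 3 | 7-(benzyloxy)-2-[4-(benzyloxy)phenyl]-3-methoxy-4-oxo-4H-chromen-5-yl 3-(trimethylsilyl)prop-2-ynoate | C[Si](C)(C)C#CC(=O)Oc1cc(OCc2ccccc2)cc2oc(-c3ccc(OCc4ccccc4)cc3)c(OC)c(=O)c12
F4 | step 6 | 5-(tert-butyldimethylsilyloxy)-8-[4-(tert-butyldimethylsilyloxy)phenyl]-9-methoxy-3,4-dihydro-2H,10H-pyrano[2,3-f]chromene-2,10-dione | COc1c(-c2ccc(O[Si](C)(C)C(C)(C)C)cc2)oc2cc(O[Si](C)(C)C(C)(C)C)c3CCC(=O)Oc3c2c1=O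
F5 | step 6 | 7,4'-bis-O-(tert-butyldimethylsilyl) topazolin hydrate | COc1c(-c2ccc(O[Si](C)(C)C(C)(C)C)cc2)oc2cc(O[Si](C)(C)C(C)(C)C)c(CCC(C)(C)O)c(O)c2c1=O
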